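## Retrosynthetic overview

1. Haterumaimide F ⇐ desilylation and succinimide closure (amide N onto the acyl-oxazolidinone carbonyl) of a syn-aldol adduct. The C12–C13 bond is made by an intermolecular Evans boron aldol between a C12 decalin aldehyde and a succinamoyl oxazolidinone, which sets C12 and C13.
2. Aldehyde ⇐ 6β-silyloxy-8(17)-ene pivalate. The exocyclic alkene is restored by Pd/formate hydrogenolysis of a C17 allylic acetate; the 6β-OH comes from α-face hydride reduction of a 7-en-6-one.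
3. 7-En-6-one ⇐ allylic oxidation at C6 of a 17-acetoxy-7-ene ⇐ SN2′ transposition of the 7-hydroxy-8(17)-ene (SeO2 on the exocyclic alkene).
4. Exocyclic alkene ⇐ dehydration of the 8α-ol obtained by reducing 2α-chlorosclareolide ⇐ radical C2–H chlorination of (+)-sclareolide (C5, C9, C10 from the chiral pool).
5. Rings: rings A and B arrive as the trans-decalin of sclareolide (its lactone is opened in step 2); the only ring built is the succinimide, closed in step 17.

Assumption: labdane numbering (C1–C20; α = face opposite the C10 methyl) is used for all decalin compounds; (+)-sclareolide, (R)-4-benzyl-2-oxazolidinone, succinic anhydride and all reagents are bought.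

## Route

Step 1
Reactants: 1 (+)-sclareolide
Product: 2 2α-chlorosclareolide
Conditions: N-tert-butyl-N-chloro-3,5-bis(trifluoromethyl)benzamide (1.2 equiv), Cs2CO3, PhH, 55 °C, visible light
Reagents that add atoms: N-tert-butyl-N-chloro-3,5-bis(trifluoromethyl)benzamide, CC(C)(C)N(Cl)C(=O)c1cc(cc(c1)C(F)(F)F)C(F)(F)F
Why: Radical C–H chlorination (amidyl-radical hydrogen abstraction, then chlorine-atom transfer): the bulky electrophilic amidyl radical takes the most accessible, electron-rich methylene hydrogen at C2, far from the deactivating lactone, and chlorine is delivered to the α (equatorial) face anti to the axial C4β and C10 methyls, which sets C2 (S), while C5, C9 and C10 come unchanged from sclareolide.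

Step 2
Reactants: 2 2α-chlorosclareolide
Product: 3 2α-chloro-13,14,15,16-tetranorlabdane-8α,12-diol
Conditions: LiAlH4, THF, 0 °C
Reagents that add atoms: none
Why: Hydride reduction of the lactone; at 0 °C the secondary alkyl chloride is inert and no stereocentre is touched.

Step 3
Reactants: 3 2α-chloro-13,14,15,16-tetranorlabdane-8α,12-diol
Product: 4 2α-chloro-8α-hydroxy-13,14,15,16-tetranorlabdan-12-yl pivalate
Conditions: PivCl, pyridine, DMAP (cat.), CH2Cl2, 0 °C → rt
Reagents that add atoms: pivaloyl chloride, CC(C)(C)C(Cl)=O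
Why: Chemoselective esterification: the primary alcohol is acylated while the hindered tertiary 8α-alcohol does not react.

Step 4
Reactants: 4 2α-chloro-8α-hydroxy-13,14,15,16-tetranorlabdan-12-yl pivalate
Product: 6 2α-chloro-13,14,15,16-tetranorlabd-8(17)-en-12-yl pivalate, via chlorosulfite ester 5 (not isolated)
Conditions: SOCl2, pyridine, CH2Cl2, −78 °C
Reagents that add atoms: none
Why: Regioselective E2 dehydration: the equatorial chlorosulfite has no anti-periplanar ring hydrogen, so pyridine removes a C17 methyl hydrogen and the exocyclic alkene dominates.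

Step 5
Reactants: 6 2α-chloro-13,14,15,16-tetranorlabd-8(17)-en-12-yl pivalate
Product: 7 2α-chloro-7α-hydroxy-13,14,15,16-tetranorlabd-8(17)-en-12-yl pivalate
Conditions: SeO2 (0.5 equiv), t-BuOOH, CH2Cl2, rt
Reagents that add atoms: selenium dioxide, O=[Se]=O (transfers the O atom, reloaded by the peroxide); tert-butyl hydroperoxide, CC(C)(C)OO
Why: SeO2 allylic oxidation (ene reaction then [2,3]-shift) hydroxylates the allylic ring methylene C7 from the open α face; this centre is erased again in step 6.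

Step 6
Reactants: 7 2α-chloro-7α-hydroxy-13,14,15,16-tetranorlabd-8(17)-en-12-yl pivalate
Product: 9 17-bromo-2α-chloro-13,14,15,16-tetranorlabd-7-en-12-yl pivalate, via allylic dibromophosphite 8 (not isolated)
Conditions: PBr3, pyridine (cat.), Et2O, −20 → 0 °C
Reagents that add atoms: phosphorus tribromide, BrP(Br)Br
Why: SN2′ bromination: bromide attacks the unhindered terminal CH2 of the activated allylic phosphite (any secondary bromide equilibrates), giving the thermodynamically favoured primary bromide with the trisubstituted 7,8-alkene.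

Step 7
Reactants: 9 17-bromo-2α-chloro-13,14,15,16-tetranorlabd-7-en-12-yl pivalate
Product: 10 17-acetoxy-2α-chloro-13,14,15,16-tetranorlabd-7-en-12-yl pivalate
Conditions: CsOAc, DMF, rt
Reagents that add atoms: cesium acetate, CC(=O)[O-].[Cs+]
Why: SN2 displacement of the primary allylic bromide by acetate; the equatorial secondary chloride at C2 is far slower.

Step 8
Reactants: 10 17-acetoxy-2α-chloro-13,14,15,16-tetranorlabd-7-en-12-yl pivalate
Product: 11 17-acetoxy-2α-chloro-6-oxo-13,14,15,16-tetranorlabd-7-en-12-yl pivalate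
Conditions: CrO3, 3,5-dimethylpyrazole, CH2Cl2, −20 °C
Reagents that add atoms: chromium trioxide, O=[Cr](=O)=O
Why: Chromium-mediated allylic oxidation of the ring methylene C6 next to the trisubstituted alkene gives the 7-en-6-one, the usual outcome for drim-7-enes, since C9–H is tertiary and shielded and C17 is deactivated by its acetate.

Step 9
Reactants: 11 17-acetoxy-2α-chloro-6-oxo-13,14,15,16-tetranorlabd-7-en-12-yl pivalate
Product: 12 17-acetoxy-2α-chloro-6β-hydroxy-13,14,15,16-tetranorlabd-7-en-12-yl pivalate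
Conditions: NaBH4, CeCl3·7H2O, MeOH, −20 → 0 °C
Reagents that add atoms: none
Why: Luche 1,2-reduction: hydride adds to the C6 carbonyl from the α face because the β face is blocked by the axial C10 and C4β methyls, which sets the axial 6β-alcohol (C6 R in the target).

Step 10
Reactants: 12 17-acetoxy-2α-chloro-6β-hydroxy-13,14,15,16-tetranorlabd-7-en-12-yl pivalate
Product: 13 17-acetoxy-2α-chloro-6β-(triethylsilyloxy)-13,14,15,16-tetranorlabd-7-en-12-yl pivalate
Conditions: Et3SiOTf, 2,6-lutidine, CH2Cl2, −40 → 0 °C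
Reagents that add atoms: triethylsilyl trifluoromethanesulfonate, CC[Si](CC)(CC)OS(=O)(=O)C(F)(F)F
Why: Silyl triflate silylation is strong enough for the hindered axial alcohol, and the buffered conditions do not ionise the allylic system.

Step 11
Reactants: 13 17-acetoxy-2α-chloro-6β-(triethylsilyloxy)-13,14,15,16-tetranorlabd-7-en-12-yl pivalate
Product: 14 2α-chloro-6β-(triethylsilyloxy)-13,14,15,16-tetranorlabd-8(17)-en-12-yl pivalate
Conditions: Pd(OAc)2 (5 mol %), PBu3 (20 mol %), HCO2NH4, dioxane, 100 °C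
Reagents that add atoms: none
Why: Tsuji palladium-catalysed formate hydrogenolysis of the allylic acetate: the σ-allylpalladium formate carries palladium on the primary C17 and hands hydride to C7 through a cyclic transition state, which regenerates the exocyclic 8(17)-alkene.

Step 12
Reactants: 14 2α-chloro-6β-(triethylsilyloxy)-13,14,15,16-tetranorlabd-8(17)-en-12-yl pivalate
Product: 15 2α-chloro-6β-(triethylsilyloxy)-13,14,15,16-tetranorlabd-8(17)-en-12-ol
Conditions: i-Bu2AlH, CH2Cl2, −78 °C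
Reagents that add atoms: none
Why: Reductive cleavage of the pivalate ester; silyl ether, alkene and chloride are untouched.

Step 13
Reactants: 15 2α-chloro-6β-(triethylsilyloxy)-13,14,15,16-tetranorlabd-8(17)-en-12-ol
Product: 16 2α-chloro-6β-(triethylsilyloxy)-13,14,15,16-tetranorlabd-8(17)-en-12-al
Conditions: Dess–Martin periodinane, pyridine, CH2Cl2, 0 °C → rt
Reagents that add atoms: none
Why: Dess–Martin oxidation of the primary alcohol to the aldehyde; the α-carbon C11 is a CH2, so nothing can epimerise.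

Step 14
Reactants: 17 (R)-4-benzyl-2-oxazolidinone; 18 succinic anhydride
Product: 20 4-[(R)-4-benzyl-2-oxooxazolidin-3-yl]-4-oxobutanoic acid, via lithium oxazolidinide 19 (not isolated)
Conditions: n-BuLi, THF, −78 °C; then 18, −78 → 0 °C; aq. HCl
Reagents that add atoms: none
Why: N-acylation of the lithiated oxazolidinone by ring opening of the cyclic anhydride.

Step 15
Reactants: 20 4-[(R)-4-benzyl-2-oxooxazolidin-3-yl]-4-oxobutanoic acid
Product: 22 4-[(R)-4-benzyl-2-oxooxazolidin-3-yl]-4-oxobutanamide, via isobutyl mixed anhydride 21 (not isolated)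
Conditions: i-BuOCOCl, N-methylmorpholine, THF, −15 °C; then NH3 (0.5 M in dioxane, 1.1 equiv)
Reagents that add atoms: ammonia, N
Why: Mixed-anhydride amidation: ammonia attacks the far more electrophilic mixed carbonic anhydride and spares the N-acyloxazolidinone.

Step 16
Reactants: 22 4-[(R)-4-benzyl-2-oxooxazolidin-3-yl]-4-oxobutanamide; 16 2α-chloro-6β-(triethylsilyloxy)-13,14,15,16-tetranorlabd-8(17)-en-12-al
Product: 24 (12S,13R) syn-aldol adduct, (2R,3S)-2-(2-amino-2-oxoethyl)-3-hydroxy acyl oxazolidinone carrying the 2α-chloro-6β-(triethylsilyloxy)-8(17)-ene decalin on C11, via Z-boron enolate 23 (not isolated)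
Conditions: 22 (1.5 equiv), Bu2BOTf (3.3 equiv), i-Pr2NEt (3.6 equiv), CH2Cl2, −78 → 0 °C; 16, −78 → 0 °C; pH 7 buffer, MeOH, H2O2
Reagents that add atoms: none
Why: Evans syn-aldol reaction: the Z-boron enolate reacts through a closed chair (Zimmerman–Traxler) transition state on the face opposite the (R)-benzyl group, which sets C12 (S) and C13 (R) under reagent control, while the primary amide is held as a boron imidate by the extra Bu2BOTf.

Step 17
Reactants: 24 (12S,13R) syn-aldol adduct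
Product: 25 6-O-triethylsilyl haterumaimide F
Conditions: DBU, THF, 0 °C → rt
Reagents that add atoms: none
Why: Intramolecular acyl substitution (5-exo-trig): the amide nitrogen attacks the activated N-acyloxazolidinone carbonyl, closing the succinimide and releasing the auxiliary under base too mild for retro-aldol or C13 epimerisation.

Step 18
Reactants: 25 6-O-triethylsilyl haterumaimide F
Product: 26 haterumaimide F
Conditions: HF·pyridine, pyridine, THF, 0 °C → rt
Reagents that add atoms: none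
Why: Fluoride desilylation under buffered conditions that leave the exocyclic alkene, the β-hydroxy imide and the chloride intact.

## Compound list

1 | (+)-sclareolide | C[C@@]12CC[C@H]3C(C)(C)CCC[C@]3(C)[C@H]1CC(=O)O2 | starting material
2 | 2α-chlorosclareolide | C[C@@]12CC[C@H]3C(C)(C)C[C@H](Cl)C[C@]3(C)[C@H]1CC(=O)O2 | intermediate
3 | 2α-chloro-13,14,15,16-tetranorlabdane-8α,12-diol | C[C@@]1(O)CC[C@H]2C(C)(C)C[C@H](Cl)C[C@]2(C)[C@H]1CCO | intermediate
4 | 2α-chloro-8α-hydroxy-13,14,15,16-tetranorlabdan-12-yl pivalate | C[C@@]1(O)CC[C@H]2C(C)(C)C[C@H](Cl)C[C@]2(C)[C@H]1CCOC(=O)C(C)(C)C | intermediate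
5 | 8α-chlorosulfite ester of 4 (not isolated) | C[C@@]1(OS(Cl)=O)CC[C@H]2C(C)(C)C[C@H](Cl)C[C@]2(C)[C@H]1CCOC(=O)C(C)(C)C | intermediate
6 | 2α-chloro-13,14,15,16-tetranorlabd-8(17)-en-12-yl pivalate | C=C1CC[C@H]2C(C)(C)C[C@H](Cl)C[C@]2(C)[C@H]1CCOC(=O)C(C)(C)C | intermediate
7 | 2α-chloro-7α-hydroxy-13,14,15,16-tetranorlabd-8(17)-en-12-yl pivalate | C=C1[C@H](O)C[C@H]2C(C)(C)C[C@H](Cl)C[C@]2(C)[C@H]1CCOC(=O)C(C)(C)C | intermediate
8 | 7α-dibromophosphite of 7 (not isolated) | C=C1[C@H](OP(Br)Br)C[C@H]2C(C)(C)C[C@H](Cl)C[C@]2(C)[C@H]1CCOC(=O)C(C)(C)C | intermediate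
9 | 17-bromo-2α-chloro-13,14,15,16-tetranorlabd-7-en-12-yl pivalate | BrCC1=CC[C@H]2C(C)(C)C[C@H](Cl)C[C@]2(C)[C@H]1CCOC(=O)C(C)(C)C | intermediate
10 | 17-acetoxy-2α-chloro-13,14,15,16-tetranorlabd-7-en-12-yl pivalate | CC(=O)OCC1=CC[C@H]2C(C)(C)C[C@H](Cl)C[C@]2(C)[C@H]1CCOC(=O)C(C)(C)C | intermediate
11 | 17-acetoxy-2α-chloro-6-oxo-13,14,15,16-tetranorlabd-7-en-12-yl pivalate | CC(=O)OCC1=CC(=O)[C@H]2C(C)(C)C[C@H](Cl)C[C@]2(C)[C@H]1CCOC(=O)C(C)(C)C | intermediate
12 | 17-acetoxy-2α-chloro-6β-hydroxy-13,14,15,16-tetranorlabd-7-en-12-yl pivalate | CC(=O)OCC1=C[C@@H](O)[C@H]2C(C)(C)C[C@H](Cl)C[C@]2(C)[C@H]1CCOC(=O)C(C)(C)C | intermediate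
13 | 17-acetoxy-2α-chloro-6β-(triethylsilyloxy)-13,14,15,16-tetranorlabd-7-en-12-yl pivalate | CC(=O)OCC1=C[C@@H](O[Si](CC)(CC)CC)[C@H]2C(C)(C)C[C@H](Cl)C[C@]2(C)[C@H]1CCOC(=O)C(C)(C)C | intermediate
14 | 2α-chloro-6β-(triethylsilyloxy)-13,14,15,16-tetranorlabd-8(17)-en-12-yl pivalate | C=C1C[C@@H](O[Si](CC)(CC)CC)[C@H]2C(C)(C)C[C@H](Cl)C[C@]2(C)[C@H]1CCOC(=O)C(C)(C)C | intermediate
15 | 2α-chloro-6β-(triethylsilyloxy)-13,14,15,16-tetranorlabd-8(17)-en-12-ol | C=C1C[C@@H](O[Si](CC)(CC)CC)[C@H]2C(C)(C)C[C@H](Cl)C[C@]2(C)[C@H]1CCO | intermediate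
16 | 2α-chloro-6β-(triethylsilyloxy)-13,14,15,16-tetranorlabd-8(17)-en-12-al | C=C1C[C@@H](O[Si](CC)(CC)CC)[C@H]2C(C)(C)C[C@H](Cl)C[C@]2(C)[C@H]1CC=O | intermediate
17 | (R)-4-benzyl-2-oxazolidinone | O=C1N[C@H](Cc2ccccc2)CO1 | starting material
18 | succinic anhydride | O=C1CCC(=O)O1 | starting material
19 | lithium salt of 17 (not isolated) | [Li+].O=C1[N-][C@H](Cc2ccccc2)CO1 | intermediate
20 | 4-[(R)-4-benzyl-2-oxooxazolidin-3-yl]-4-oxobutanoic acid | OC(=O)CCC(=O)N1[C@H](Cc2ccccc2)COC1=O | intermediate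
21 | isobutyl carbonic mixed anhydride of 20 (not isolated) | CC(C)COC(=O)OC(=O)CCC(=O)N1[C@H](Cc2ccccc2)COC1=O | intermediate
22 | 4-[(R)-4-benzyl-2-oxooxazolidin-3-yl]-4-oxobutanamide | NC(=O)CCC(=O)N1[C@H](Cc2ccccc2)COC1=O | intermediate
23 | Z-dibutylboron enolate of 22 (not isolated; amide drawn free) | CCCCB(CCCC)O/C(=C\CC(N)=O)N1[C@H](Cc2ccccc2)COC1=O | intermediate
24 | (12S,13R) syn-aldol adduct of 16 and 22 | C=C1C[C@@H](O[Si](CC)(CC)CC)[C@H]2C(C)(C)C[C@H](Cl)C[C@]2(C)[C@H]1C[C@H](O)[C@@H](CC(N)=O)C(=O)N1[C@H](Cc2ccccc2)COC1=O | intermediate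
25 | 6-O-triethylsilyl haterumaimide F | C=C1C[C@@H](O[Si](CC)(CC)CC)[C@H]2C(C)(C)C[C@H](Cl)C[C@]2(C)[C@H]1C[C@H](O)[C@H]1CC(=O)NC1=O | intermediate
26 | haterumaimide F | C=C1C[C@@H](O)[C@H]2C(C)(C)C[C@H](Cl)C[C@]2(C)[C@H]1C[C@H](O)[C@H]1CC(=O)NC1=O | target

## Step count and risks

Total step count: 18. Longest linear sequence: 16 (steps 1–13 and 16–18); steps 14–15 make the aldol partner.

Steps most likely to fail:

**Step 8 (allylic oxidation at C6).** The pseudo-axial C6–H sits under two axial methyls, and C9–H can compete. Fallback, setting out from 6 and coming back at 14: the C6 oxygen is brought in by epoxidation of a 6-en-8-one instead of C–H oxidation. Ozonolysis of 6 (O3, CH2Cl2/MeOH, −78 °C; Me2S) gives the 17-nor-8-ketone F1. Kinetic enolisation toward C7 (LiN(i-Pr)2, Me3SiCl, THF, −78 °C) gives the silyl enol ether F2, and Saegusa–Ito dehydrogenation (Pd(OAc)2, MeCN) gives the 6-en-8-one F3. Alkaline H2O2 (NaOH, MeOH, 0 °C) epoxidises from the open α face to the 6α,7α-epoxy ketone F4, and Wittig methylenation (Ph3P=CH2, THF) gives the vinyl epoxide F5. Formate hydrogenolysis with zerovalent palladium (Pd2(dba)3·CHCl3, PBu3, HCO2H, Et3N, dioxane) delivers hydride to C7 and gives the 6α-hydroxy-8(17)-ene F6. Dess–Martin oxidation to the β,γ-unsaturated 6-ketone F7 and immediate NaBH4 reduction (MeOH, −20 °C, hydride from the α face) give the 6β-alcohol F8, whose silylation (Et3SiOTf, 2,6-lutidine) is 14.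

**Step 11 (regiochemistry of the formate hydrogenolysis).** Hydride delivery to C17 or β-hydride elimination to a diene would lose the exocyclic alkene. Fallback, setting out from 13 and coming back at 14: a reductive allylic transposition through a diazene. K2CO3 in MeOH at 0 °C removes only the acetate to give the primary allylic alcohol F9. Mitsunobu reaction with 2-nitrobenzenesulfonylhydrazide (PPh3, diethyl azodicarboxylate, THF, −30 °C) gives the N-allyl sulfonylhydrazine F10. On warming to rt it loses the sulfinic acid to the allylic diazene F11, whose retro-ene loss of N2 places hydrogen on C7 and the double bond at C8=C17, which is 14.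

**Step 16 (boron aldol with a free primary amide).** The amide may bind boron unproductively or close to succinimide before the aldol. Fallback, setting out from 17 (with 16) and coming back at 24: the amide is carried as a nitrile. Commercial 3-cyanopropanoic acid is activated as its pivalic mixed anhydride F12 (PivCl, Et3N, THF, −20 °C) and coupled with 17 (LiCl) to give (R)-4-benzyl-3-(3-cyanopropanoyl)oxazolidin-2-one F13. Its Z-boron enolate F14 (Bu2BOTf, i-Pr2NEt, CH2Cl2, −78 → 0 °C) adds to 16 in the same Evans syn sense to give the nitrile aldol adduct F15. Neutral platinum-catalysed hydration ([PtH(PMe2OH)(PMe2O)2H], EtOH/H2O, 80 °C) turns the nitrile into the primary amide, which is 24.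

Further compounds
F1 | step 8 | 2α-chloro-8-oxo-13,14,15,16,17-pentanorlabdan-12-yl pivalate | O=C1CC[C@H]2C(C)(C)C[C@H](Cl)C[C@]2(C)[C@H]1CCOC(=O)C(C)(C)C
F2 | step 8 | 8-trimethylsilyloxy-7-ene silyl enol ether of F1 | C[Si](C)(C)OC1=CC[C@H]2C(C)(C)C[C@H](Cl)C[C@]2(C)[C@H]1CCOC(=O)C(C)(C)C
F3 | step 8 | 2α-chloro-8-oxo-13,14,15,16,17-pentanorlabd-6-en-12-yl pivalate | O=C1C=C[C@H]2C(C)(C)C[C@H](Cl)C[C@]2(C)[C@H]1CCOC(=O)C(C)(C)C
F4 | step 8 | 2α-chloro-6α,7α-epoxy-8-oxo-13,14,15,16,17-pentanorlabdan-12-yl pivalate | O=C1[C@@H]2O[C@@H]2[C@H]3C(C)(C)C[C@H](Cl)C[C@]3(C)[C@H]1CCOC(=O)C(C)(C)C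
F5 | step 8 | 2α-chloro-6α,7α-epoxy-13,14,15,16-tetranorlabd-8(17)-en-12-yl pivalate | C=C1[C@@H]2O[C@@H]2[C@H]3C(C)(C)C[C@H](Cl)C[C@]3(C)[C@H]1CCOC(=O)C(C)(C)C
F6 | step 8 | 2α-chloro-6α-hydroxy-13,14,15,16-tetranorlabd-8(17)-en-12-yl pivalate | C=C1C[C@H](O)[C@H]2C(C)(C)C[C@H](Cl)C[C@]2(C)[C@H]1CCOC(=O)C(C)(C)C
F7 | step 8 | 2α-chloro-6-oxo-13,14,15,16-tetranorlabd-8(17)-en-12-yl pivalate | C=C1CC(=O)[C@H]2C(C)(C)C[C@H](Cl)C[C@]2(C)[C@H]1CCOC(=O)C(C)(C)C
F8 | step 8 | 2α-chloro-6β-hydroxy-13,14,15,16-tetranorlabd-8(17)-en-12-yl pivalate | C=C1C[C@@H](O)[C@H]2C(C)(C)C[C@H](Cl)C[C@]2(C)[C@H]1CCOC(=O)C(C)(C)C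
F9 | step 11 | 2α-chloro-17-hydroxy-6β-(triethylsilyloxy)-13,14,15,16-tetranorlabd-7-en-12-yl pivalate | OCC1=C[C@@H](O[Si](CC)(CC)CC)[C@H]2C(C)(C)C[C@H](Cl)C[C@]2(C)[C@H]1CCOC(=O)C(C)(C)C
F10 | step 11 | N-(C17-allyl)-N-(2-nitrobenzenesulfonyl)hydrazine from F9 | NN(CC1=C[C@@H](O[Si](CC)(CC)CC)[C@H]2C(C)(C)C[C@H](Cl)C[C@]2(C)[C@H]1CCOC(=O)C(C)(C)C)S(=O)(=O)c1ccccc1[N+](=O)[O-]
F11 | step 11 | C17 allylic diazene from F10 | N=NCC1=C[C@@H](O[Si](CC)(CC)CC)[C@H]2C(C)(C)C[C@H](Cl)C[C@]2(C)[C@H]1CCOC(=O)C(C)(C)C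
F12 | step 16 | 3-cyanopropanoic pivalic anhydride | N#CCCC(=O)OC(=O)C(C)(C)C
F13 | step 16 | (R)-4-benzyl-3-(3-cyanopropanoyl)oxazolidin-2-one | N#CCCC(=O)N1[C@H](Cc2ccccc2)COC1=O
F14 | step 16 | Z-dibutylboron enolate of F13 | CCCCB(CCCC)O/C(=C\CC#N)N1[C@H](Cc2ccccc2)COC1=O
F15 | step 16 | (12S,13R) syn-aldol adduct of 16 and F13 (nitrile in place of the amide of 24) | C=C1C[C@@H](O[Si](CC)(CC)CC)[C@H]2C(C)(C)C[C@H](Cl)C[C@]2(C)[C@H]1C[C@H](O)[C@@H](CC#N)C(=O)N1[C@H](Cc2ccccc2)COC1=O
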